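## The problem

CNP0243348.0 (compound 20) is an achiral prenylated bibenzyl. It is a 2,2-dimethyl-2H-chromene whose benzo ring (ring A) carries a hydroxyl at C5, a 3-methylbut-2-enyl group at C6 and a 2-(4-hydroxyphenyl)ethyl chain (ring B) at C7. Ring A is pentasubstituted: C4a, C5, C6, C7 and C8a are all substituted and only C8 bears hydrogen. The difficulty is therefore regiochemical: which resorcinol oxygen becomes O1, which ring carbon takes the pyran carbon C4, and how prenyl is placed at C6 and not at C8. There is no stereocentre, so nothing has to be set or relayed. Three groups are fragile: the styrenic C3=C4 bond (hydrogenation, acid, oxidants), the prenyl group ortho to a free phenol (acid closes it to a chroman), and the electron-rich phenols (oxidation). The C5 phenol and the ring B phenol must also be told apart, because only the C5 oxygen is to carry the allyl unit destined for C6. The enabling feature is that C4 hangs on C4a, the carbon between C5–O and C8a–O. If C4 is brought in as the formyl carbon of a 2,6-dihydroxybenzaldehyde with the side chain para to it, the two hydroxyls are mirror images and closure through either gives the same chromene. The hydroxyl left over is the C5 phenol, whose only free ortho carbon is C6.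

## Retrosynthesis

Positions follow chromene numbering (O1, C2, C3, C4, C4a, C5–C8, C8a).

**20 from 19 (O–Si at ring B).** The ring B phenol must stay masked while the C5 phenol alone is alkylated. A triisopropylsilyl ether is chosen over a smaller silyl ether because it has to pass hot aqueous base (step 4), an alkyllithium (step 5) and aqueous acid (step 6). It still leaves under buffered fluoride, which touches neither C3=C4 nor the prenyl group. Compound 19 differs from 20 only by this group.

**19 from 17, 16, and 14 plus 15 (C6–CH2 bond of the prenyl group, then the C5 O–C bond).** Direct electrophilic prenylation of 14 would have to choose between C6 and C8 and between carbon and oxygen, and its acidic medium would close the product to a chroman. The [3,3] shift of the 1,1-dimethylallyl ether 17 delivers the five-carbon unit from the C5 oxygen to an ortho carbon and inverts it to the linear prenyl group. The ortho carbons are C4a (quaternary) and C6, and only the dienone at C6 (18) can tautomerise to a phenol. A tertiary allyl ether cannot be made by direct substitution, so 17 is reached by semi-hydrogenation of the propargyl ether 16. Compound 16 comes from 14 and the tertiary propargylic chloride 15 under copper catalysis. The forward steps must stop hydrogen uptake at the alkene and keep the Claisen medium free of acid.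

**14 from 10 plus 11 (C4–C3 and O1–C2; key step).** Annulating a free resorcinol with an enal would cut C4–C4a instead and must choose between two ring carbons. An aryl propargyl ether cyclisation would need mono-etherification of a symmetric diol and then a choice between two ortho carbons. The chosen cut already has C4 on C4a as a formyl group. Precursor 10 has a mirror plane through the formyl carbon and the side chain, and 11 is a catalogue boronic acid. The forward reaction must transfer the alkenyl group to the aldehyde carbon through an iminium ion, then lose the amine and close the ring. It needs chemoselectivity only.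

**10 from 9 and 7 (C4a–CHO bond).** Electrophilic formylation of a 5-alkylresorcinol goes to the carbon between a hydroxyl and the chain, which is the wrong site. Lithiation has the opposite preference: the carbon flanked by two methoxymethyl ethers is the most acidic and doubly chelated. Compound 7 is therefore lithiated to 8 and formylated to 9, and the acetals are hydrolysed to 10. The methoxymethyl groups serve first as directing groups and then leave under dilute acid that spares the aryl triisopropylsilyl ether.

**7 from 3 plus 5 through 6 (bridge CH2–ring B bond).** An olefination and hydrogenation route would need a benzylic phosphonium salt made over several steps plus a separate reduction. Hydroboration of styrene 3 and B-alkyl Suzuki–Miyaura coupling of borane 6 with aryl bromide 5 form the saturated two-carbon bridge in one flask. The forward reaction asks for anti-Markovnikov hydroboration and for coupling that outruns beta-hydride elimination.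

**3 from 2 and 1; 5 from 4.** Styrene 3 comes from aldehyde 2 by methylenation, and 2 from 3,5-dihydroxybenzaldehyde 1 by acetal protection. Bromide 5 is the silyl ether of 4-bromophenol 4. Both 1 and 4 are commodity phenols.

## Roads not taken

**Alternative 1:** Ring A is cut at C4a–C5 and C6–C7. The pyran stays intact in the bicyclic 2-pyranone A2 (2,2-dimethyl-7-[2-(4-tert-butyldimethylsilyloxyphenyl)ethyl]-2H,5H-pyrano[4,3-b]pyran-5-one), and C5 and C6 come from the siloxyalkyne A3 (triisopropyl(5-methylhex-4-en-1-ynyloxy)silane).
- Forward step: A3 adds across lactone carbons 3 and 6 of A2, and decarboxylative cycloreversion of the bridged adduct leaves the bis-silyl ether A1 of the target.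
- Merits: the step is convergent and places all five ring A substituents in one operation. The polarity of the ynol ether matches the lactone, the C5 oxygen arrives already differentiated, and no late Claisen step is needed. In regiochemical completeness it is better than the chosen plan.
- Weak points: A2 is a 4-alkoxy-6-alkyl-2-pyranone, an electron-rich and sluggish diene, and here it meets an electron-rich alkyne. The cycloaddition would need temperatures at which siloxyalkynes isomerise to silylketenes and the dienyl ether of A2 can ring-open. A3 is moisture-sensitive and must be made by ynolate chemistry, and two different silyl groups have to come off at the end.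
- Comparison: the chosen plan pays with a three-step ether, semi-hydrogenation and Claisen sequence. Against that it sets catalogue building blocks, standard reactions and a ring closure whose regiochemistry is settled by the symmetry of 10.

**Alternative 2:** Ring A is cut at C4a–C8a, C5–C6 and C8–C8a. The components are cyclobutenone A5 (2-(3-methylbut-2-enyl)-3-[2-(4-tert-butyldimethylsilyloxyphenyl)ethyl]cyclobut-2-en-1-one) and the same siloxyalkyne A3.
- Forward step: a Danheiser benzannulation. Heat opens A5 to a vinylketene, which adds A3 in a [2+2] sense; four-electron opening and six-electron closure give phenol A4 (2,4-bis(3-methylbut-2-enyl)-3-(triisopropylsilyloxy)-5-[2-(4-tert-butyldimethylsilyloxyphenyl)ethyl]phenol).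
- Merits: the ring is assembled regiospecifically with the two oxygens differentiated, and the C6 prenyl group is in place without a sigmatropic step. That is an advantage over the chosen plan.
- Weak points: the pyran is not formed in the key step. It must be closed afterwards by dehydrogenative cyclisation of the prenyl group ortho to the free phenol with a quinone oxidant, in a molecule with a second prenyl group and a bibenzyl bridge that are also oxidisable. A5 is an unsymmetrical 2,3-dialkylcyclobutenone and needs a regiocontrolled synthesis of its own. The ynol ether problems of Alternative 1 return.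
- Comparison: the chosen plan forms the pyran directly and without an oxidant, and needs fewer operations from purchasable materials.

**Alternative 3:** The cuts are the C3=C4 double bond and the trisubstituted double bond of the prenyl group. The precursor is A7 (2-allyl-5-(2-methylbut-3-en-2-yloxy)-6-vinyl-3-[2-(4-tert-butyldimethylsilyloxyphenyl)ethyl]phenol).
- Forward step: second-generation Grubbs catalyst RuCl2(H2IMes)(PCy3)(=CHPh) in A8 (2-methylbut-2-ene) closes the pyran by ring-closing metathesis of the C4a vinyl group with the 1,1-dimethylallyl ether. The same catalyst turns the C6 allyl group into prenyl by cross metathesis, giving the ring B silyl ether A6 of the target.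
- Merits: the conditions are neutral and mild, a free phenol is tolerated, and both olefins are made in one flask by well-known metathesis types. This end-game is gentler than the thermal Claisen step of the chosen plan.
- Weak points: all the regiochemical work moves into A7. It needs a vinyl group between two differentiated oxygens, a tertiary allyl ether on one of two equivalent hydroxyls, and an allyl group at C6 that would itself come from a Claisen rearrangement. The vinyl group would most simply come from the same kind of aldehyde as 10, so the route passes the chosen precursor and then adds steps. The tertiary allyl ether ortho to a vinyl group is also prone to premature rearrangement.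
- Comparison: the chosen plan turns the aldehyde into the chromene in one step and uses the leftover phenol as the handle for C6.

Key step: step 7

Remark on the chemistry: the target has no stereocentre. The stereocentres of the transient intermediates 12 and 18 form as racemates and disappear in the same flask, so no structure below carries a stereodescriptor.

## Route

Step 1
Reactants: 1 3,5-dihydroxybenzaldehyde
Product: 2 3,5-bis(methoxymethoxy)benzaldehyde
Conditions: MOMCl, i-Pr2NEt, CH2Cl2, 0 °C to rt
Reagents that add atoms: chloromethyl methyl ether, COCCl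
Why: O-alkylation of both phenols to methoxymethyl acetals; the non-enolisable aldehyde is inert, and the acetals later direct the lithiation of step 5 and leave with dilute acid.

Step 2
Reactants: 2 3,5-bis(methoxymethoxy)benzaldehyde
Product: 3 1,3-bis(methoxymethoxy)-5-vinylbenzene
Conditions: Ph3PCH3Br, KOt-Bu, THF, 0 °C to rt
Reagents that add atoms: methyltriphenylphosphonium bromide, C[P+](c1ccccc1)(c1ccccc1)c1ccccc1.[Br-]
Why: Wittig methylenation of an aryl aldehyde with the unstabilised ylide; the acetals are stable to the base.

Step 3
Reactants: 4 4-bromophenol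
Product: 5 (4-bromophenoxy)triisopropylsilane
Conditions: TIPSCl, imidazole, DMF, rt
Reagents that add atoms: triisopropylsilyl chloride, CC(C)[Si](Cl)(C(C)C)C(C)C
Why: imidazole-promoted silylation of a phenol; the hindered aryl triisopropylsilyl ether is chosen because it resists aqueous base, butyllithium and dilute acid in steps 4 to 6 and is still cleaved by fluoride.

Step 4
Reactants: 3 1,3-bis(methoxymethoxy)-5-vinylbenzene; 5 (4-bromophenoxy)triisopropylsilane
Product: 7 triisopropyl[4-[2-[3,5-bis(methoxymethoxy)phenyl]ethyl]phenoxy]silane, via B-alkyl-9-borabicyclononane 6 (not isolated)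
Conditions: 9-BBN-H, THF, 0 °C to rt; then 5, PdCl2(dppf)·CH2Cl2 (cat.), aq. K3PO4, DMF, 60 °C
Reagents that add atoms: none
Why: anti-Markovnikov hydroboration of the styrene puts boron on the terminal carbon, and the primary alkylborane 6 couples with the aryl bromide in a B-alkyl Suzuki–Miyaura reaction; the wide-bite-angle dppf ligand favours reductive elimination over beta-hydride elimination, so the saturated bridge forms without a separate hydrogenation.

Step 5
Reactants: 7 triisopropyl[4-[2-[3,5-bis(methoxymethoxy)phenyl]ethyl]phenoxy]silane
Product: 9 2,6-bis(methoxymethoxy)-4-[2-(4-triisopropylsilyloxyphenyl)ethyl]benzaldehyde, via aryllithium 8 (not isolated)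
Conditions: n-BuLi, TMEDA, THF, 0 °C; DMF, 0 °C to rt; H2O
Reagents that add atoms: N,N-dimethylformamide, CN(C)C=O
Why: directed ortho-metalation; the carbon between the two acetal ethers is doubly chelated and the most acidic, so it is lithiated in preference to the sites next to one ether or next to the bulky silyloxy group, and the aryllithium is formylated by the formamide.

Step 6
Reactants: 9 2,6-bis(methoxymethoxy)-4-[2-(4-triisopropylsilyloxyphenyl)ethyl]benzaldehyde
Product: 10 2,6-dihydroxy-4-[2-(4-triisopropylsilyloxyphenyl)ethyl]benzaldehyde
Conditions: 3 M aq. HCl, THF, 45 °C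
Reagents that add atoms: none
Why: acid hydrolysis of the two aryl methoxymethyl acetals, helped by hydrogen bonding of the freed phenols to the aldehyde; the aryl triisopropylsilyl ether is stable to dilute aqueous acid.

Step 7
Reactants: 10 2,6-dihydroxy-4-[2-(4-triisopropylsilyloxyphenyl)ethyl]benzaldehyde; 11 2-methylprop-1-enylboronic acid
Product: 14 2,2-dimethyl-7-[2-(4-triisopropylsilyloxyphenyl)ethyl]-2H-chromen-5-ol, via allylic amine 12 (not isolated), via ortho-quinone methide 13 (not isolated)
Conditions: Bn2NH (1 equiv), 1,4-dioxane, 90 °C
Reagents that add atoms: none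
Why: Dibenzylamine condenses with the aldehyde of 10 to an iminium ion, and an ortho phenoxide binds the boronic acid 11 as a tetracoordinate boronate. From this ate complex the 2-methylprop-1-enyl group migrates intramolecularly to the iminium carbon (borono-Mannich step), forming C4–C3 and giving allylic amine 12. At 90 °C the ortho phenol expels dibenzylamine from 12 to give ortho-quinone methide 13, a 1-oxatriene. Thermal six-electron oxa-electrocyclisation of 13 (disrotatory) forms O1–C2 at the gem-dimethyl terminus and closes the six-membered pyran, driven by rearomatisation of ring A. The closest known reaction type is the amine-promoted condensation of salicylaldehydes with alkenylboronic acids to 2H-chromenes. No stereocentre remains in 14; the one in 12 is racemic and is erased on elimination. The step needs alkenyl transfer to outrun aminal formation and protodeboronation, and the boron-binding ortho phenol secures this by making the transfer intramolecular. The choice between the two hydroxyls is removed by the mirror plane of 10, and the one not used is left as the C5 phenol for step 8.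

Step 8
Reactants: 14 2,2-dimethyl-7-[2-(4-triisopropylsilyloxyphenyl)ethyl]-2H-chromen-5-ol; 15 3-chloro-3-methylbut-1-yne
Product: 16 2,2-dimethyl-5-(2-methylbut-3-yn-2-yloxy)-7-[2-(4-triisopropylsilyloxyphenyl)ethyl]-2H-chromene
Conditions: CuCl2·2H2O (cat.), DBU, MeCN, 0 °C
Reagents that add atoms: none
Why: copper-catalysed propargylic substitution of the tertiary chloride by the only free phenoxide, through a copper acetylide-derived electrophile; at 0 °C the tertiary aryl propargyl ether is far below the temperature at which such ethers cyclise.

Step 9
Reactants: 16 2,2-dimethyl-5-(2-methylbut-3-yn-2-yloxy)-7-[2-(4-triisopropylsilyloxyphenyl)ethyl]-2H-chromene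
Product: 17 2,2-dimethyl-5-(2-methylbut-3-en-2-yloxy)-7-[2-(4-triisopropylsilyloxyphenyl)ethyl]-2H-chromene
Conditions: H2 (1 atm), Pd/CaCO3 poisoned with Pb(OAc)2, quinoline, EtOAc, rt, stopped after 1 equiv H2
Reagents that add atoms: none
Why: Lindlar semi-hydrogenation; the terminal alkyne binds the poisoned palladium surface much more strongly than the vinyl group formed or the hindered, conjugated C3=C4 bond, so uptake can be stopped at the alkene.

Step 10
Reactants: 17 2,2-dimethyl-5-(2-methylbut-3-en-2-yloxy)-7-[2-(4-triisopropylsilyloxyphenyl)ethyl]-2H-chromene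
Product: 19 2,2-dimethyl-6-(3-methylbut-2-enyl)-7-[2-(4-triisopropylsilyloxyphenyl)ethyl]-2H-chromen-5-ol, via ortho-dienone 18 (not isolated)
Conditions: PhNEt2, 130 °C, Ar
Reagents that add atoms: none
Why: aromatic Claisen rearrangement; the [3,3] shift moves the allyl terminus from the C5 oxygen to C6 and inverts the 1,1-dimethylallyl unit to prenyl, and dienone 18 tautomerises to the phenol. Attack at C4a gives a dienone that cannot enolise and reverts, and the basic solvent keeps the ortho-prenylphenol from closing to a chroman.

Step 11
Reactants: 19 2,2-dimethyl-6-(3-methylbut-2-enyl)-7-[2-(4-triisopropylsilyloxyphenyl)ethyl]-2H-chromen-5-ol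
Product: 20 7-[2-(4-hydroxyphenyl)ethyl]-2,2-dimethyl-6-(3-methylbut-2-enyl)-2H-chromen-5-ol (CNP0243348.0)
Conditions: Bu4NF, AcOH, THF, 0 °C to rt
Reagents that add atoms: none
Why: fluoride cleavage of the aryl silyl ether, driven by the Si–F bond; acetic acid keeps the electron-rich phenols protonated, and neither alkene is touched.

## Compound list

1 | 3,5-dihydroxybenzaldehyde | O=Cc1cc(O)cc(O)c1 | starting material
2 | 3,5-bis(methoxymethoxy)benzaldehyde | O=Cc1cc(OCOC)cc(OCOC)c1 | intermediate
3 | 1,3-bis(methoxymethoxy)-5-vinylbenzene | C=Cc1cc(OCOC)cc(OCOC)c1 | intermediate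
4 | 4-bromophenol | Oc1ccc(Br)cc1 | starting material
5 | (4-bromophenoxy)triisopropylsilane | CC(C)[Si](Oc1ccc(Br)cc1)(C(C)C)C(C)C | intermediate
6 | 9-[2-[3,5-bis(methoxymethoxy)phenyl]ethyl]-9-borabicyclo[3.3.1]nonane | COCOc1cc(CCB2C3CCCC2CCC3)cc(OCOC)c1 | intermediate
7 | triisopropyl[4-[2-[3,5-bis(methoxymethoxy)phenyl]ethyl]phenoxy]silane | COCOc1cc(CCc2ccc(O[Si](C(C)C)(C(C)C)C(C)C)cc2)cc(OCOC)c1 | intermediate
8 | [2,6-bis(methoxymethoxy)-4-[2-(4-triisopropylsilyloxyphenyl)ethyl]phenyl]lithium | [Li]c1c(OCOC)cc(CCc2ccc(O[Si](C(C)C)(C(C)C)C(C)C)cc2)cc1OCOC | intermediate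
9 | 2,6-bis(methoxymethoxy)-4-[2-(4-triisopropylsilyloxyphenyl)ethyl]benzaldehyde | O=Cc1c(OCOC)cc(CCc2ccc(O[Si](C(C)C)(C(C)C)C(C)C)cc2)cc1OCOC | intermediate
10 | 2,6-dihydroxy-4-[2-(4-triisopropylsilyloxyphenyl)ethyl]benzaldehyde | O=Cc1c(O)cc(CCc2ccc(O[Si](C(C)C)(C(C)C)C(C)C)cc2)cc1O | intermediate
11 | 2-methylprop-1-enylboronic acid | CC(C)=CB(O)O | starting material
12 | 2-[1-(dibenzylamino)-3-methylbut-2-enyl]-5-[2-(4-triisopropylsilyloxyphenyl)ethyl]benzene-1,3-diol (racemic) | CC(C)=CC(N(Cc1ccccc1)Cc1ccccc1)c1c(O)cc(CCc2ccc(O[Si](C(C)C)(C(C)C)C(C)C)cc2)cc1O | intermediate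
13 | 3-hydroxy-2-(3-methylbut-2-enylidene)-5-[2-(4-triisopropylsilyloxyphenyl)ethyl]cyclohexa-3,5-dien-1-one | CC(C)=CC=C1C(=O)C=C(CCc2ccc(O[Si](C(C)C)(C(C)C)C(C)C)cc2)C=C1O | intermediate
14 | 2,2-dimethyl-7-[2-(4-triisopropylsilyloxyphenyl)ethyl]-2H-chromen-5-ol | CC1(C)C=Cc2c(O)cc(CCc3ccc(O[Si](C(C)C)(C(C)C)C(C)C)cc3)cc2O1 | intermediate
15 | 3-chloro-3-methylbut-1-yne | CC(C)(Cl)C#C | starting material
16 | 2,2-dimethyl-5-(2-methylbut-3-yn-2-yloxy)-7-[2-(4-triisopropylsilyloxyphenyl)ethyl]-2H-chromene | C#CC(C)(C)Oc1cc(CCc2ccc(O[Si](C(C)C)(C(C)C)C(C)C)cc2)cc2c1C=CC(C)(C)O2 | intermediate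
17 | 2,2-dimethyl-5-(2-methylbut-3-en-2-yloxy)-7-[2-(4-triisopropylsilyloxyphenyl)ethyl]-2H-chromene | C=CC(C)(C)Oc1cc(CCc2ccc(O[Si](C(C)C)(C(C)C)C(C)C)cc2)cc2c1C=CC(C)(C)O2 | intermediate
18 | 2,2-dimethyl-6-(3-methylbut-2-enyl)-7-[2-(4-triisopropylsilyloxyphenyl)ethyl]-2H-chromen-5(6H)-one (racemic) | CC(C)=CCC1C(=O)C2=C(OC(C)(C)C=C2)C=C1CCc1ccc(O[Si](C(C)C)(C(C)C)C(C)C)cc1 | intermediate
19 | 2,2-dimethyl-6-(3-methylbut-2-enyl)-7-[2-(4-triisopropylsilyloxyphenyl)ethyl]-2H-chromen-5-ol | CC(C)=CCc1c(CCc2ccc(O[Si](C(C)C)(C(C)C)C(C)C)cc2)cc2c(c1O)C=CC(C)(C)O2 | intermediate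
20 | 7-[2-(4-hydroxyphenyl)ethyl]-2,2-dimethyl-6-(3-methylbut-2-enyl)-2H-chromen-5-ol (CNP0243348.0) | CC(C)=CCc1c(CCc2ccc(O)cc2)cc2c(c1O)C=CC(C)(C)O2 | target

## Step count and risks

Total step count: 11.
Longest linear sequence: 10 steps (from 1 through steps 1, 2 and 4 to 11; step 3 is a one-step side branch).

Least certain steps:

**Step 7 (key step).**
- What may go wrong: iminium formation may be slow at an aldehyde that is electron-rich and hydrogen-bonded on both sides, and the alkenylboronic acid may protodeboronate at 90 °C. The result would be stalled conversion.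
- Fallback: it sets out from 7 and returns at 14. Aqueous acid removes both acetals of 7 to give 5-[2-(4-triisopropylsilyloxyphenyl)ethyl]benzene-1,3-diol F1. F1 is condensed with 3-methylbut-2-enal under ethylenediammonium diacetate catalysis in refluxing toluene. This is a Knoevenagel-type attack of the ring carbon between the two hydroxyls on the iminium of the enal, followed by the same six-electron oxa-closure.
- Cost: regiocontrol no longer rests on symmetry. Attack at the carbon next to the side chain would give an isomeric chromene that must be separated.

**Step 4.**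
- What may go wrong: transmetalation of the alkylborane may be incomplete, and protodeboronation or beta-hydride elimination may divert the alkyl group. Prolonged hot aqueous base could also cause some loss of the silyl ether.
- Fallback: it sets out from 3 and 5 and returns at 7. A Mizoroki–Heck coupling (Pd(OAc)2, P(o-tol)3, Et3N, DMF, 100 °C) gives [4-[(E)-2-[3,5-bis(methoxymethoxy)phenyl]ethenyl]phenoxy]triisopropylsilane F2. Hydrogenation of F2 over Pd/C in EtOAc then gives 7; the acetals and the silyl ether are inert to both steps.

**Step 9.**
- What may go wrong: over-reduction of the new vinyl group, giving an ether that cannot rearrange, or partial saturation of C3=C4 if hydrogen uptake is not stopped in time.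
- Fallback: it sets out from 14 and returns at 17, with no hydrogenation. 2-Methylbut-3-en-2-ol is deprotonated with n-BuLi and acylated with Boc2O to give tert-butyl 2-methylbut-3-en-2-yl carbonate F3. Pd(PPh3)4 (zerovalent palladium) in THF at 0 °C then joins 14 and F3 in a Tsuji–Trost O-allylation. Under kinetic control the phenoxide attacks the more substituted terminus of the 1,1-dimethylallyl palladium complex and gives 17 directly.

**Step 10.**
- What may go wrong: the tertiary allyl ether may fragment by ionisation or a retro-ene path and return 14. The allyl unit may migrate to C8 through the C4a dienone and a second [3,3] shift. The ortho-prenylphenol may cyclise to a chroman if traces of acid are present.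
- Fallback: it sets out from 14 and returns at 19. Allyl bromide and K2CO3 in acetone give 5-(allyloxy)-2,2-dimethyl-7-[2-(4-triisopropylsilyloxyphenyl)ethyl]-2H-chromene F4. Thermal Claisen rearrangement of this primary allyl ether, which has no easy ionisation path, gives 6-allyl-2,2-dimethyl-7-[2-(4-triisopropylsilyloxyphenyl)ethyl]-2H-chromen-5-ol F5. Cross metathesis of F5 with 2-methylbut-2-ene, using second-generation Grubbs catalyst RuCl2(H2IMes)(PCy3)(=CHPh), converts allyl into prenyl and gives 19. The hindered cis C3=C4 bond next to the quaternary carbon is expected to stay out of the metathesis.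

Further compounds
F1 | step 7 | 5-[2-(4-triisopropylsilyloxyphenyl)ethyl]benzene-1,3-diol | Oc1cc(O)cc(CCc2ccc(O[Si](C(C)C)(C(C)C)C(C)C)cc2)c1
F2 | step 4 | [4-[(E)-2-[3,5-bis(methoxymethoxy)phenyl]ethenyl]phenoxy]triisopropylsilane | COCOc1cc(/C=C/c2ccc(O[Si](C(C)C)(C(C)C)C(C)C)cc2)cc(OCOC)c1
F3 | step 9 | tert-butyl 2-methylbut-3-en-2-yl carbonate | C=CC(C)(C)OC(=O)OC(C)(C)C
F4 | step 10 | 5-(allyloxy)-2,2-dimethyl-7-[2-(4-triisopropylsilyloxyphenyl)ethyl]-2H-chromene | C=CCOc1cc(CCc2ccc(O[Si](C(C)C)(C(C)C)C(C)C)cc2)cc2c1C=CC(C)(C)O2
F5 | step 10 | 6-allyl-2,2-dimethyl-7-[2-(4-triisopropylsilyloxyphenyl)ethyl]-2H-chromen-5-ol | C=CCc1c(CCc2ccc(O[Si](C(C)C)(C(C)C)C(C)C)cc2)cc2c(c1O)C=CC(C)(C)O2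
A1 | alternative 1 | tert-butyldimethylsilyl (ring B) and triisopropylsilyl (C5) bis-ether of the target | CC(C)=CCc1c(CCc2ccc(O[Si](C)(C)C(C)(C)C)cc2)cc2c(c1O[Si](C(C)C)(C(C)C)C(C)C)C=CC(C)(C)O2
A2 | alternative 1 | 2,2-dimethyl-7-[2-(4-tert-butyldimethylsilyloxyphenyl)ethyl]-2H,5H-pyrano[4,3-b]pyran-5-one | O=C1OC(CCc2ccc(O[Si](C)(C)C(C)(C)C)cc2)=CC2=C1C=CC(C)(C)O2
A3 | alternative 1 | triisopropyl(5-methylhex-4-en-1-ynyloxy)silane | CC(C)=CCC#CO[Si](C(C)C)(C(C)C)C(C)C
A4 | alternative 2 | 2,4-bis(3-methylbut-2-enyl)-3-(triisopropylsilyloxy)-5-[2-(4-tert-butyldimethylsilyloxyphenyl)ethyl]phenol | Oc1cc(CCc2ccc(O[Si](C)(C)C(C)(C)C)cc2)c(CC=C(C)C)c(O[Si](C(C)C)(C(C)C)C(C)C)c1CC=C(C)C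
A5 | alternative 2 | 2-(3-methylbut-2-enyl)-3-[2-(4-tert-butyldimethylsilyloxyphenyl)ethyl]cyclobut-2-en-1-one | CC(C)=CCC1=C(CCc2ccc(O[Si](C)(C)C(C)(C)C)cc2)CC1=O
A6 | alternative 3 | 7-[2-(4-tert-butyldimethylsilyloxyphenyl)ethyl]-2,2-dimethyl-6-(3-methylbut-2-enyl)-2H-chromen-5-ol | CC(C)=CCc1c(CCc2ccc(O[Si](C)(C)C(C)(C)C)cc2)cc2c(c1O)C=CC(C)(C)O2
A7 | alternative 3 | 2-allyl-5-(2-methylbut-3-en-2-yloxy)-6-vinyl-3-[2-(4-tert-butyldimethylsilyloxyphenyl)ethyl]phenol | C=CCc1c(CCc2ccc(O[Si](C)(C)C(C)(C)C)cc2)cc(OC(C)(C)C=C)c(C=C)c1O
A8 | alternative 3 | 2-methylbut-2-ene | CC=C(C)C
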